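**Retrosynthetic overview**

1. Locants: ring carbons C1–C14 run from the lactone carbinol C1 (O, Me) through C2, C3, C4 (bears C15), C5 (OH), C6, C7 (Me, oxolane O), C8, C9, C10 (oxolane O), C11 (=CH2), C12, C13 to C14 (OH); C15 is the acrylate α-carbon, C16 the C=O and C17 the exo-CH2. The target is opened at O1–C16 (lactonisation) and C15=C17 (Peterson methylenation with CH2O, silicon leaving on O5), giving macrocycle 29/28.
2. Macrocycle 28 comes from open-chain 26 in one anionic cascade: a silicon-tethered 5-exo Michael addition (C15–C4) generates a sulfonyl carbanion at C3, which opens the C1/C2 oxirane (C2–C3).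
3. 26 is assembled from vinyl carbinol 19, phenyl vinyl sulfone 20 (cross-metathesis) and the chlorosilyl acetate 25 (O5–Si tether).
4. 19 comes from geraniol (two Sharpless epoxidations set C7 and C10 of the cis-oxolane) and the (S)-epoxy ketone 13 (C13, C14, C1, C2); a CBS reduction sets C14 and a catalytic vinyl-zinc addition sets C5.
5. Enabling feature: O5 sits on the carbon next to C4, so an O–Si–C15 tether closes a five-membered 1-oxa-2-silacyclopentane onto C4; and C1 carries the lactone oxygen next to the C2 methylene, so C1–O/C2 can be carried as a 2,2-disubstituted oxirane whose CH2 closes the ring. Ring order: oxolane (step 5), oxirane (carried from 13), oxasilolane plus fourteen-membered carbocycle (step 20), ε-lactone (step 22).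

Key step: step 20

Remark: the stereocentres C3 and C15 of 27–29 should form as mixtures and are destroyed later, so they are left unspecified in the SMILES.

**Route**

Step 1
Reactants: 1 geraniol
Product: 2 (2S,3S)-2,3-epoxygeraniol
Conditions: Ti(OiPr)4 (cat.), L-(+)-diethyl tartrate, t-BuOOH, 4 Å MS, CH2Cl2, −20 °C
Reagents that add atoms: tert-butyl hydroperoxide, CC(C)(C)OO
Why: Sharpless asymmetric epoxidation of the primary allylic alcohol, in which the L-(+)-tartrate should deliver the (2S,3S)-epoxide and so fix the future C7.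

Step 2
Reactants: 2 (2S,3S)-2,3-epoxygeraniol
Product: 3 (3S)-3,7-dimethyloct-6-ene-1,3-diol
Conditions: NaAlH2(OCH2CH2OMe)2, THF, 0 °C
Reagents that add atoms: none
Why: Hydroxyl-directed hydride opening of a 2,3-epoxy alcohol at C2 should give the 1,3-diol and leave the tertiary C–O stereocentre untouched.

Step 3
Reactants: 3 (3S)-3,7-dimethyloct-6-ene-1,3-diol
Product: 4 (3S)-1-[(4-methoxybenzyl)oxy]-3,7-dimethyloct-6-en-3-ol
Conditions: NaH (1.05 equiv), 4-methoxybenzyl chloride, Bu4NI (cat.), THF–DMF, 0 °C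
Reagents that add atoms: 4-methoxybenzyl chloride, COc1ccc(CCl)cc1
Why: Williamson etherification should take place at the primary alkoxide only, the tertiary hydroxyl being too hindered.

Step 4
Reactants: 4 (3S)-1-[(4-methoxybenzyl)oxy]-3,7-dimethyloct-6-en-3-ol
Product: 5 (2E,6S)-8-[(4-methoxybenzyl)oxy]-2,6-dimethyloct-2-ene-1,6-diol
Conditions: SeO2 (0.2 equiv), t-BuOOH, salicylic acid (cat.), CH2Cl2, 20 °C
Reagents that add atoms: tert-butyl hydroperoxide, CC(C)(C)OO (oxygen delivered through SeO2, O=[Se]=O)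
Why: Riley allylic oxidation (ene reaction then [2,3]-shift) should hydroxylate the (E)-methyl group of the trisubstituted alkene, which becomes C12.

Step 5
Reactants: 5 (2E,6S)-8-[(4-methoxybenzyl)oxy]-2,6-dimethyloct-2-ene-1,6-diol
Product: 7 (2S)-2-[(2R,5S)-5-{2-[(4-methoxybenzyl)oxy]ethyl}-5-methyloxolan-2-yl]propane-1,2-diol, via epoxy alcohol 6 (not isolated)
Conditions: Ti(OiPr)4, L-(+)-diethyl tartrate, t-BuOOH, 4 Å MS, CH2Cl2, −20 °C; then CSA (cat.), 0 °C
Reagents that add atoms: tert-butyl hydroperoxide, CC(C)(C)OO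
Why: Sharpless asymmetric epoxidation should give the (2S,3S)-epoxy alcohol, which the tertiary hydroxyl opens 5-exo-tet at C10 with inversion, so that C10 becomes R and the oxolane is 2,5-cis.

Step 6
Reactants: 7 (2S)-2-[(2R,5S)-5-{2-[(4-methoxybenzyl)oxy]ethyl}-5-methyloxolan-2-yl]propane-1,2-diol
Product: 8 (2R,5S)-5-{2-[(4-methoxybenzyl)oxy]ethyl}-5-methyl-2-[(2S)-2-methyloxiran-2-yl]oxolane
Conditions: NaH (2.2 equiv), 1-(p-toluenesulfonyl)imidazole, THF, 0 → 20 °C
Reagents that add atoms: none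
Why: Selective tosylation of the primary hydroxyl and intramolecular Williamson closure by the tertiary alkoxide should give the terminal oxirane in one pot.

Step 7
Reactants: 8 (2R,5S)-5-{2-[(4-methoxybenzyl)oxy]ethyl}-5-methyl-2-[(2S)-2-methyloxiran-2-yl]oxolane
Product: 9 2-[(2R,5S)-5-{2-[(4-methoxybenzyl)oxy]ethyl}-5-methyloxolan-2-yl]prop-2-en-1-ol
Conditions: Et2Al(TMP) (TMP = 2,2,6,6-tetramethylpiperidide), toluene, 0 °C
Reagents that add atoms: none
Why: Base-promoted isomerisation of an epoxide to an allylic alcohol with a bulky dialkylaluminium amide should remove a proton from the unhindered methyl group and so create the C11 exocyclic methylene and the C12 carbinol.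

Step 8
Reactants: 9 2-[(2R,5S)-5-{2-[(4-methoxybenzyl)oxy]ethyl}-5-methyloxolan-2-yl]prop-2-en-1-ol
Product: 10 (2R,5S)-2-(3-bromoprop-1-en-2-yl)-5-{2-[(4-methoxybenzyl)oxy]ethyl}-5-methyloxolane
Conditions: CBr4, PPh3, CH2Cl2, 0 °C
Reagents that add atoms: carbon tetrabromide, BrC(Br)(Br)Br
Why: Appel bromination of a primary allylic alcohol, where allylic transposition would be degenerate because both allyl termini are CH2.

Step 9
Reactants: 11 (±)-3-methylbut-3-en-2-ol
Product: 12 (1R)-1-[(2S)-2-methyloxiran-2-yl]ethan-1-ol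
Conditions: Ti(OiPr)4 (0.1 equiv), D-(−)-diisopropyl tartrate, t-BuOOH (0.45 equiv), 4 Å MS, CH2Cl2, −20 °C
Reagents that add atoms: tert-butyl hydroperoxide, CC(C)(C)OO
Why: Sharpless kinetic resolution, in which the D-(−)-tartrate should epoxidise the (R)-alcohol fast and erythro-selectively and so set the (S)-oxirane carbon (future C1).

Step 10
Reactants: 12 (1R)-1-[(2S)-2-methyloxiran-2-yl]ethan-1-ol
Product: 13 1-[(2S)-2-methyloxiran-2-yl]ethan-1-one
Conditions: Dess–Martin periodinane, NaHCO3, CH2Cl2, 0 °C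
Reagents that add atoms: none
Why: Dess–Martin oxidation removes the relay carbinol centre and keeps the quaternary oxirane centre, which has no α-hydrogen.

Step 11
Reactants: 10 (2R,5S)-2-(3-bromoprop-1-en-2-yl)-5-{2-[(4-methoxybenzyl)oxy]ethyl}-5-methyloxolane; 13 1-[(2S)-2-methyloxiran-2-yl]ethan-1-one
Product: 14 4-[(2R,5S)-5-{2-[(4-methoxybenzyl)oxy]ethyl}-5-methyloxolan-2-yl]-1-[(2S)-2-methyloxiran-2-yl]pent-4-en-1-one
Conditions: 13, LiN(iPr)2, THF, −78 °C; then 10, DMPU, −78 → −30 °C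
Reagents that add atoms: none
Why: Alkylation of the kinetic methyl-ketone enolate (the only enolisable side) with the reactive allylic bromide should join C12 to C13.

Step 12
Reactants: 14 4-[(2R,5S)-5-{2-[(4-methoxybenzyl)oxy]ethyl}-5-methyloxolan-2-yl]-1-[(2S)-2-methyloxiran-2-yl]pent-4-en-1-one
Product: 15 (1S)-4-[(2R,5S)-5-{2-[(4-methoxybenzyl)oxy]ethyl}-5-methyloxolan-2-yl]-1-[(2S)-2-methyloxiran-2-yl]pent-4-en-1-ol
Conditions: (R)-2-methyl-CBS-oxazaborolidine (0.2 equiv), catecholborane, toluene, −78 °C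
Reagents that add atoms: none
Why: Corey–Bakshi–Shibata reduction under catalyst control, with the quaternary oxiranyl carbon as the large group, should give the (14S)-alcohol, and catecholborane should spare the alkenes.

Step 13
Reactants: 15 (1S)-4-[(2R,5S)-5-{2-[(4-methoxybenzyl)oxy]ethyl}-5-methyloxolan-2-yl]-1-[(2S)-2-methyloxiran-2-yl]pent-4-en-1-ol
Product: 16 tert-butyldimethylsilyl ether of 15
Conditions: TBSCl, imidazole, DMF, 35 °C
Reagents that add atoms: tert-butyldimethylsilyl chloride, CC(C)(C)[Si](C)(C)Cl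
Why: Silylation under weakly basic conditions protects O14 without Payne rearrangement of the neighbouring oxirane.

Step 14
Reactants: 16 tert-butyldimethylsilyl ether of 15
Product: 17 2-[(2S,5R)-5-{(5S)-5-[(tert-butyldimethylsilyl)oxy]-5-[(2S)-2-methyloxiran-2-yl]pent-1-en-2-yl}-2-methyloxolan-2-yl]ethan-1-ol
Conditions: DDQ, CH2Cl2–pH 7 buffer, 0 °C
Reagents that add atoms: none
Why: Oxidative cleavage of the 4-methoxybenzyl ether should leave the silyl ether, the oxirane and the alkenes untouched.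

Step 15
Reactants: 17 2-[(2S,5R)-5-{(5S)-5-[(tert-butyldimethylsilyl)oxy]-5-[(2S)-2-methyloxiran-2-yl]pent-1-en-2-yl}-2-methyloxolan-2-yl]ethan-1-ol
Product: 18 2-[(2S,5R)-5-{(5S)-5-[(tert-butyldimethylsilyl)oxy]-5-[(2S)-2-methyloxiran-2-yl]pent-1-en-2-yl}-2-methyloxolan-2-yl]acetaldehyde
Conditions: Dess–Martin periodinane, NaHCO3, CH2Cl2, 0 °C
Reagents that add atoms: none
Why: Dess–Martin oxidation gives the C5 aldehyde under buffered, non-epimerising conditions.

Step 16
Reactants: 18 2-[(2S,5R)-5-{(5S)-5-[(tert-butyldimethylsilyl)oxy]-5-[(2S)-2-methyloxiran-2-yl]pent-1-en-2-yl}-2-methyloxolan-2-yl]acetaldehyde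
Product: 19 (2S)-1-[(2S,5R)-5-{(5S)-5-[(tert-butyldimethylsilyl)oxy]-5-[(2S)-2-methyloxiran-2-yl]pent-1-en-2-yl}-2-methyloxolan-2-yl]but-3-en-2-ol
Conditions: Zn(CH=CH2)2 (1.5 equiv), (+)-DAIB (0.1 equiv), toluene, 0 °C
Reagents that add atoms: divinylzinc, C=C[Zn]C=C
Why: Amino-alcohol-catalysed enantioselective alkenylzinc addition should transfer vinyl to the Re face of the aldehyde to give the (5S)-carbinol, and any C5 epimer would be a separable diastereomer.

Step 17
Reactants: 19 (2S)-1-[(2S,5R)-5-{(5S)-5-[(tert-butyldimethylsilyl)oxy]-5-[(2S)-2-methyloxiran-2-yl]pent-1-en-2-yl}-2-methyloxolan-2-yl]but-3-en-2-ol; 20 phenyl vinyl sulfone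
Product: 21 (2S,3E)-1-[(2S,5R)-5-{(5S)-5-[(tert-butyldimethylsilyl)oxy]-5-[(2S)-2-methyloxiran-2-yl]pent-1-en-2-yl}-2-methyloxolan-2-yl]-4-(phenylsulfonyl)but-3-en-2-ol
Conditions: 20 (3 equiv), RuCl2(H2IMes)(=CH-C6H4-2-OiPr) (Hoveyda–Grubbs second-generation catalyst, 5 mol %), CH2Cl2, 40 °C
Reagents that add atoms: none
Why: Cross-metathesis of the monosubstituted alkene with the electron-poor vinyl sulfone should be E-selective and should leave the 1,1-disubstituted C11 methylene untouched.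

Step 18
Reactants: 22 methyl bromoacetate; 23 dichlorodi(propan-2-yl)silane
Product: 25 methyl 2-[chlorodi(propan-2-yl)silyl]acetate, via Reformatsky reagent 24 (not isolated)
Conditions: Zn, THF, 40 °C; then 23 (2 equiv), 0 → 20 °C
Reagents that add atoms: none
Why: C-silylation of a Reformatsky reagent by a chlorosilane is the standard entry to α-silyl acetates, and the excess of dichlorosilane should prevent double substitution.

Step 19
Reactants: 21 (2S,3E)-1-[(2S,5R)-5-{(5S)-5-[(tert-butyldimethylsilyl)oxy]-5-[(2S)-2-methyloxiran-2-yl]pent-1-en-2-yl}-2-methyloxolan-2-yl]-4-(phenylsulfonyl)but-3-en-2-ol; 25 methyl 2-[chlorodi(propan-2-yl)silyl]acetate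
Product: 26 methyl 2-[{[(2S,3E)-1-[(2S,5R)-5-{(5S)-5-[(tert-butyldimethylsilyl)oxy]-5-[(2S)-2-methyloxiran-2-yl]pent-1-en-2-yl}-2-methyloxolan-2-yl]-4-(phenylsulfonyl)but-3-en-2-yl]oxy}di(propan-2-yl)silyl]acetate
Conditions: 25, imidazole, CH2Cl2, 0 °C
Reagents that add atoms: none
Why: O-silylation of the secondary allylic alcohol installs the O5–Si–C15 tether under conditions too mild for oxa-Michael or epoxide side reactions.

Step 20
Reactants: 26 methyl 2-[{[(2S,3E)-1-[(2S,5R)-5-{(5S)-5-[(tert-butyldimethylsilyl)oxy]-5-[(2S)-2-methyloxiran-2-yl]pent-1-en-2-yl}-2-methyloxolan-2-yl]-4-(phenylsulfonyl)but-3-en-2-yl]oxy}di(propan-2-yl)silyl]acetate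
Product: 28 macrocyclic hydroxy sulfone (fourteen-membered carbocycle fused to the oxasilolane; see list), via dilithio Michael adduct 27 (not isolated)
Conditions: LiN(iPr)2 (2.4 equiv), THF (0.002 M), −78 °C; then DMPU, −78 → 0 °C; AcOH
Reagents that add atoms: none
Why: Proposed new method: LiN(iPr)2 deprotonates the α-silyl ester at C15 and the enolate adds 5-exo-trig to the (E)-vinyl sulfone (C15–C4), closing the 1-oxa-2-silacyclopentane and leaving an α-sulfonyl carbanion at C3, while the second equivalent of base turns C15 back into the α-silyl enolate so that retro-Michael cleavage is blocked and no C–H acid is left to quench C3. The C3 carbanion then opens the 2,2-disubstituted oxirane at its CH2 terminus (C3–C2) in a 14-exo-tet closure of the carbocycle and releases the C1 alkoxide with retention at C1. The closest known reaction types are the Michael-initiated ring closure, the silicon-tethered 5-exo cyclisation of allylic alcohols and the sulfone-carbanion/epoxide macrocyclisation used for cembranoids. C4 is set by the C5 stereocentre through the tether (C6 pseudo-equatorial in a chair-like transition state, so that C3 and C6 end up trans on the oxasilolane), whereas C3 and C15 form as mixtures and are destroyed later. The step needs chemoselective enolisation of the SiCH2CO2Me group next to a vinyl sulfone and an oxirane (secured by the acidifying silicon and by fast intramolecular trapping) and attack on the oxirane by C3 and not by the hindered enolate (secured by the much higher nucleophilicity of the sulfonyl carbanion and by high dilution).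

Step 21
Reactants: 28 macrocyclic hydroxy sulfone
Product: 29 macrocyclic hydroxy ester (C3 now CH2; see list)
Conditions: SmI2 (6 equiv), HMPA, t-BuOH, THF, −20 °C
Reagents that add atoms: none
Why: Reductive desulfonylation of an alkyl phenyl sulfone by electron transfer is done before any acrylate is present and should leave the α-silyl ester, the silyl ethers and the alkene untouched.

Step 22
Reactants: 29 macrocyclic hydroxy ester
Product: 31 silanol lactone (α-methylene ε-lactone; see list), via dilithium dialkoxide 30 (not isolated)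
Conditions: LiN(iPr)2 (2.3 equiv), THF, −78 → −40 °C; CH2O (gas), −78 → 20 °C; AcOH
Reagents that add atoms: formaldehyde, C=O
Why: Peterson olefination of the α-silyl ester enolate with formaldehyde should create C15=C17 while the silicon stays on O5 as a silanolate (so O5 cannot lactonise), and the C1 alkoxide should then close the seven-membered lactone onto the methyl ester by transesterification.

Step 23
Reactants: 31 silanol lactone
Product: 32 CNP0289823.1
Conditions: HF·pyridine, pyridine, THF, 0 → 20 °C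
Reagents that add atoms: none
Why: Buffered fluoride-mediated desilylation should remove the O14 silyl ether and the O5 silanol residue without base, so that the free C5 hydroxyl cannot translactonise onto C16.

**Compound list**

1 | geraniol, (2E)-3,7-dimethylocta-2,6-dien-1-ol | CC(C)=CCC/C(C)=C/CO | starting material
2 | (2S,3S)-2,3-epoxygeraniol, [(2S,3S)-3-methyl-3-(4-methylpent-3-en-1-yl)oxiran-2-yl]methanol | OC[C@@H]1O[C@@]1(C)CCC=C(C)C | intermediate
3 | (3S)-3,7-dimethyloct-6-ene-1,3-diol | OCC[C@](O)(C)CCC=C(C)C | intermediate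
4 | (3S)-1-[(4-methoxybenzyl)oxy]-3,7-dimethyloct-6-en-3-ol | COc1ccc(COCC[C@](O)(C)CCC=C(C)C)cc1 | intermediate
5 | (2E,6S)-8-[(4-methoxybenzyl)oxy]-2,6-dimethyloct-2-ene-1,6-diol | COc1ccc(COCC[C@](O)(C)CC/C=C(\C)CO)cc1 | intermediate
6 | (3S)-5-[(2S,3S)-3-(hydroxymethyl)-3-methyloxiran-2-yl]-1-[(4-methoxybenzyl)oxy]-3-methylpentan-3-ol | COc1ccc(COCC[C@](O)(C)CC[C@@H]2O[C@@]2(C)CO)cc1 | intermediate
7 | (2S)-2-[(2R,5S)-5-{2-[(4-methoxybenzyl)oxy]ethyl}-5-methyloxolan-2-yl]propane-1,2-diol | COc1ccc(COCC[C@]2(C)CC[C@@H](O2)[C@@](C)(O)CO)cc1 | intermediate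
8 | (2R,5S)-5-{2-[(4-methoxybenzyl)oxy]ethyl}-5-methyl-2-[(2S)-2-methyloxiran-2-yl]oxolane | COc1ccc(COCC[C@]2(C)CC[C@@H](O2)[C@]3(C)CO3)cc1 | intermediate
9 | 2-[(2R,5S)-5-{2-[(4-methoxybenzyl)oxy]ethyl}-5-methyloxolan-2-yl]prop-2-en-1-ol | COc1ccc(COCC[C@]2(C)CC[C@@H](O2)C(=C)CO)cc1 | intermediate
10 | (2R,5S)-2-(3-bromoprop-1-en-2-yl)-5-{2-[(4-methoxybenzyl)oxy]ethyl}-5-methyloxolane | COc1ccc(COCC[C@]2(C)CC[C@@H](O2)C(=C)CBr)cc1 | intermediate
11 | (±)-3-methylbut-3-en-2-ol | CC(O)C(C)=C | starting material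
12 | (1R)-1-[(2S)-2-methyloxiran-2-yl]ethan-1-ol | C[C@@H](O)[C@]1(C)CO1 | intermediate
13 | 1-[(2S)-2-methyloxiran-2-yl]ethan-1-one | CC(=O)[C@]1(C)CO1 | intermediate
14 | 4-[(2R,5S)-5-{2-[(4-methoxybenzyl)oxy]ethyl}-5-methyloxolan-2-yl]-1-[(2S)-2-methyloxiran-2-yl]pent-4-en-1-one | COc1ccc(COCC[C@]2(C)CC[C@@H](O2)C(=C)CCC(=O)[C@]3(C)CO3)cc1 | intermediate
15 | (1S)-4-[(2R,5S)-5-{2-[(4-methoxybenzyl)oxy]ethyl}-5-methyloxolan-2-yl]-1-[(2S)-2-methyloxiran-2-yl]pent-4-en-1-ol | COc1ccc(COCC[C@]2(C)CC[C@@H](O2)C(=C)CC[C@H](O)[C@]3(C)CO3)cc1 | intermediate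
16 | tert-butyl({(1S)-4-[(2R,5S)-5-{2-[(4-methoxybenzyl)oxy]ethyl}-5-methyloxolan-2-yl]-1-[(2S)-2-methyloxiran-2-yl]pent-4-en-1-yl}oxy)dimethylsilane | COc1ccc(COCC[C@]2(C)CC[C@@H](O2)C(=C)CC[C@H](O[Si](C)(C)C(C)(C)C)[C@]3(C)CO3)cc1 | intermediate
17 | 2-[(2S,5R)-5-{(5S)-5-[(tert-butyldimethylsilyl)oxy]-5-[(2S)-2-methyloxiran-2-yl]pent-1-en-2-yl}-2-methyloxolan-2-yl]ethan-1-ol | OCC[C@]1(C)CC[C@@H](O1)C(=C)CC[C@H](O[Si](C)(C)C(C)(C)C)[C@]2(C)CO2 | intermediate
18 | 2-[(2S,5R)-5-{(5S)-5-[(tert-butyldimethylsilyl)oxy]-5-[(2S)-2-methyloxiran-2-yl]pent-1-en-2-yl}-2-methyloxolan-2-yl]acetaldehyde | O=CC[C@]1(C)CC[C@@H](O1)C(=C)CC[C@H](O[Si](C)(C)C(C)(C)C)[C@]2(C)CO2 | intermediate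
19 | (2S)-1-[(2S,5R)-5-{(5S)-5-[(tert-butyldimethylsilyl)oxy]-5-[(2S)-2-methyloxiran-2-yl]pent-1-en-2-yl}-2-methyloxolan-2-yl]but-3-en-2-ol | C=C[C@@H](O)C[C@]1(C)CC[C@@H](O1)C(=C)CC[C@H](O[Si](C)(C)C(C)(C)C)[C@]2(C)CO2 | intermediate
20 | phenyl vinyl sulfone, (ethenesulfonyl)benzene | C=CS(=O)(=O)c1ccccc1 | starting material
21 | (2S,3E)-1-[(2S,5R)-5-{(5S)-5-[(tert-butyldimethylsilyl)oxy]-5-[(2S)-2-methyloxiran-2-yl]pent-1-en-2-yl}-2-methyloxolan-2-yl]-4-(phenylsulfonyl)but-3-en-2-ol | O=S(=O)(c1ccccc1)/C=C/[C@@H](O)C[C@]2(C)CC[C@@H](O2)C(=C)CC[C@H](O[Si](C)(C)C(C)(C)C)[C@]3(C)CO3 | intermediate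
22 | methyl bromoacetate | COC(=O)CBr | starting material
23 | dichlorodi(propan-2-yl)silane | CC(C)[Si](Cl)(Cl)C(C)C | starting material
24 | bromo(2-methoxy-2-oxoethyl)zinc (Reformatsky reagent) | COC(=O)C[Zn]Br | intermediate
25 | methyl 2-[chlorodi(propan-2-yl)silyl]acetate | COC(=O)C[Si](Cl)(C(C)C)C(C)C | intermediate
26 | methyl 2-[{[(2S,3E)-1-[(2S,5R)-5-{(5S)-5-[(tert-butyldimethylsilyl)oxy]-5-[(2S)-2-methyloxiran-2-yl]pent-1-en-2-yl}-2-methyloxolan-2-yl]-4-(phenylsulfonyl)but-3-en-2-yl]oxy}di(propan-2-yl)silyl]acetate | O=S(=O)(c1ccccc1)/C=C/[C@@H](O[Si](C(C)C)(C(C)C)CC(=O)OC)C[C@]2(C)CC[C@@H](O2)C(=C)CC[C@H](O[Si](C)(C)C(C)(C)C)[C@]3(C)CO3 | intermediate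
27 | dilithio Michael adduct: 2,2-di(propan-2-yl)-1-oxa-2-silacyclopentane (ring O on C5, C15–C4 bond) with C3 as lithiated PhSO2CH carbanion and C15 as lithium ester enolate; oxirane and open chain as in 26 | [Li+].[Li+].O=S(=O)(c1ccccc1)[CH-][C@H]2[C@H](C[C@]3(C)CC[C@@H](O3)C(=C)CC[C@H](O[Si](C)(C)C(C)(C)C)[C@]4(C)CO4)O[Si](C(C)C)(C(C)C)C2=C([O-])OC | intermediate
28 | macrocyclic hydroxy sulfone: (1S,4S,5S,7S,10R,14S)-configured fourteen-membered carbocycle C1–C14 with 1-OH, 1-Me, 3-SO2Ph (epimers), 7,10-epoxy bridge (7-Me), 11-methylidene, 14-OTBS, and a 2,2-di(propan-2-yl)-1-oxa-2-silacyclopentane fused at C4–C5 (O on C5; C15 carries CO2Me, epimers) | O=S(=O)(c1ccccc1)C2C[C@](C)(O)[C@@H](O[Si](C)(C)C(C)(C)C)CCC(=C)[C@H]3CC[C@](C)(O3)C[C@@H]4O[Si](C(C)C)(C(C)C)C(C(=O)OC)[C@@H]24 | intermediate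
29 | macrocyclic hydroxy ester: as 28 but with C3 = CH2; (1S,4S,5S,7S,10R,14S), C15 epimers | C1C[C@](C)(O)[C@@H](O[Si](C)(C)C(C)(C)C)CCC(=C)[C@H]2CC[C@](C)(O2)C[C@@H]3O[Si](C(C)C)(C(C)C)C(C(=O)OC)[C@@H]13 | intermediate
30 | dilithium dialkoxide: methyl 2-substituted acrylate at C4 (C15=C17 formed), lithium alkoxide at O1, lithium di(propan-2-yl)silanolate on O5, 14-OTBS | C=C(C(=O)OC)[C@H]1CC[C@](C)([O-])[C@@H](O[Si](C)(C)C(C)(C)C)CCC(=C)[C@H]2CC[C@](C)(O2)C[C@@H]1O[Si]([O-])(C(C)C)C(C)C.[Li+].[Li+] | intermediate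
31 | silanol lactone: (1S,4R,5S,7S,10R,14S)-configured target skeleton with 5-O–Si(iPr)2OH and 14-OTBS | C=C1C(=O)O[C@@]2(C)CC[C@H]1[C@@H](O[Si](O)(C(C)C)C(C)C)C[C@]1(C)CC[C@@H](O1)C(=C)CC[C@@H]2O[Si](C)(C)C(C)(C)C | intermediate
32 | CNP0289823.1: (1S,4R,5S,7S,10R,14S)-5,14-dihydroxy-1,7-dimethyl-11,15(17)-dimethylidene-7,10-epoxy fourteen-membered carbocycle with the C16 carboxyl lactonised onto O1 (α-methylene ε-lactone) | C=C1C(=O)O[C@@]2(C)CC[C@H]1[C@@H](O)C[C@]1(C)CC[C@@H](O1)C(=C)CC[C@@H]2O | target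

**Step count and risks**

Total step count: 23. Longest linear sequence: 20 steps (geraniol to 32 through steps 1–8, 11–17 and 19–23).

Steps most likely to fail:

1. Step 20 (Proposed new method). The C3 carbanion may be quenched by intermolecular proton transfer before it reaches the oxirane, or the oxirane may be opened intermolecularly, so that the macrocyclisation is outrun by oligomerisation. Fallback with known chemistry, from 26 back to 28: the two bond formations are run as separate reactions. LiN(SiMe3)2 (1.05 equiv) in THF at −78 °C followed by a cold AcOH quench should stop after the silicon-tethered 5-exo Michael cyclisation and give the oxasilolane sulfone F1 with the oxirane intact. F1 is then doubly deprotonated (LiN(iPr)2, 2.3 equiv, THF–HMPA, slow addition under high dilution, −78 → 0 °C) and closed by the classical sulfone-carbanion/epoxide macrocyclisation to 28.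

2. Step 22. Enolisation at the hindered C15 may be incomplete, or the tertiary C1 alkoxide may add to the new acrylate or close too slowly onto the ester, so that the one-pot olefination–lactonisation stalls at the open hydroxy acrylate. Fallback, from 29 back to 31: the order is reversed and the lactone is made from an activated acid. Me3SnOH in 1,2-dichloroethane should hydrolyse the methyl ester to the hydroxy acid F2; lactonisation with 2-methyl-6-nitrobenzoic anhydride and DMAP under dilution should give the α-silyl ε-lactone F3; Peterson methylenation of its lithium enolate with formaldehyde then gives 31.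

3. Step 16. Chelation of zinc by the β-oxolane oxygen may erode the catalyst-controlled facial selectivity of the vinyl transfer. Fallback, from 18 back to 19: CH2=CHMgBr in THF at −78 °C should give 19 together with its C5 epimer F4; Sharpless kinetic resolution of the mixture (Ti(OiPr)4, D-(−)-diisopropyl tartrate, t-BuOOH, 0.6 equiv) should epoxidise the (5R)-epimer to the epoxy alcohol F5 and leave 19, which is separated.

Further compounds
F1 | step 20 | oxasilolane sulfone, neutral 5-exo Michael adduct of 26 (PhSO2CH2 on C4, C15 carrying CO2Me, oxirane intact) | O=S(=O)(c1ccccc1)C[C@H]2[C@H](C[C@]3(C)CC[C@@H](O3)C(=C)CC[C@H](O[Si](C)(C)C(C)(C)C)[C@]4(C)CO4)O[Si](C(C)C)(C(C)C)C2C(=O)OC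
F2 | step 22 | hydroxy acid, the C16 carboxylic acid of 29 | C1C[C@](C)(O)[C@@H](O[Si](C)(C)C(C)(C)C)CCC(=C)[C@H]2CC[C@](C)(O2)C[C@@H]3O[Si](C(C)C)(C(C)C)C(C(=O)O)[C@@H]13
F3 | step 22 | α-silyl ε-lactone, C16 lactonised onto O1 with the oxasilolane still fused at C4–C5 and C15 | O=C1O[C@@]2(C)CC[C@@H]3C1[Si](C(C)C)(C(C)C)O[C@H]3C[C@]4(C)CC[C@@H](O4)C(=C)CC[C@@H]2O[Si](C)(C)C(C)(C)C
F4 | step 16 | (2R)-epimer of 19 at the carbinol carbon C5 | C=C[C@H](O)C[C@]1(C)CC[C@@H](O1)C(=C)CC[C@H](O[Si](C)(C)C(C)(C)C)[C@]2(C)CO2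
F5 | step 16 | epoxy alcohol formed from F4, (R)-carbinol with (S)-oxiranyl group | C1O[C@@H]1[C@H](O)C[C@]2(C)CC[C@@H](O2)C(=C)CC[C@H](O[Si](C)(C)C(C)(C)C)[C@]3(C)CO3
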